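The readings were computed for substances that don't exist, noise included.

Thursday's run holds the number I carry through these flasks.

all flasks: first nucleophile 105 mM; second nucleophile 54.6 mM

| run | solid substrate | protic impurity | temperature | remark | time |
|---|---|---|---|---|---|
| Monday's | 42 mM | 6.3 mM | 1 °C | run made earlier |  |
| Thursday's | 42 mM | 9.4 mM | 26 °C | run made earlier |  |
| Saturday's | 21 mM | 12.6 mM | 1 °C | run made earlier |  |
| dusk | 42 mM | 12.6 mM | 35 °C |  | 2.0 min |
| winter | 42 mM | 12.6 mM | −10 °C |  | 2.0 min |
| noon | 42 mM | 12.6 mM | 20 °C |  | 2.0 min |
| dawn | 42 mM | 12.6 mM | 5 °C |  | 2.0 min |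

- Monday's (time / min: target / %): 2.50: 7.4; 5.00: 22.7; 8.00: 39.3; 10.0: 45.4
- Thursday's (time / min: target / %): 0.417: 2.8; 1.00: 13.0; 2.00: 39.9; 3.00: 71.0
- Saturday's (time / min: target / %): 1.33: 5.1; 4.00: 25.9; 8.00: 42.2; 10.0: 45.4

(readings scatter by 0.5 percentage points)

- as a solid, counted per litre of solution: solid substrate
- the earlier runs were read with a standard deviation of 0.5 percentage points
- at the start none of the solid substrate is in solution
- what has only dissolved of solid substrate counts as not reacted

- which flask leads in amount of target, in percent of the solid substrate charged ("all alike" within 1.5 percentage points) (dusk / winter / noon / dawn / all alike)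
- how much target is there at the end, in percent of the solid substrate charged: dusk
- how much target is there at the end, in percent of the solid substrate charged: winter
- how much target is there at the end, in percent of the solid substrate charged: noon
- how much target is there at the end, in percent of the solid substrate charged: dawn

1. First I take the main step by itself, as a clock that runs faster in the warm. Monday reads 39.3% at 8.00 min and Thursday reads 39.9% at 2.00 min, so going from 1 °C to 26 °C, with 6.3 mM of protic impurity against 9.4 mM, speeds the clock by a factor of 4.00; I put that factor on the temperature, though the impurity differs too. I apply that factor in proportion to the degrees. Dusk's 2.0 min then counts as 3.29 min on Thursday's curve, later than its last reading of 71.0%. Noon's counts as 1.43 min, dawn's as 0.624 min and winter's as 0.272 min.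

2. Now I add the solid, which starts with none of it in solution, and I allow that dissolving may not speed up as a reaction does. Between its last two readings Thursday makes target at 13.1 mM min⁻¹. I call this the supply ceiling: the steepest pace of target formation read so far, which I take as what the solid can feed into solution in these flasks. It is a reading and a guess, not a bound, since that pace was still rising. Over 2.0 min that pace comes to 26.1 mM, which is 62.2% of dusk's charge, less than the clock promised. If dissolving is the rate-limiting step at dusk, the ceiling holds and the clock does not.

3. Then comes the rest. Monday and Saturday both read 45.4% at 10.0 min, and both make target more slowly over their last readings than before , which suggests to me that in the cold some material may go elsewhere. Thursday passes that level, but I still allow some loss at dusk.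

4. So I commit to dusk leading, somewhat below 62.2%. I put noon between 13.0% and 39.9%, dawn between 2.8% and 13.0%, and winter under 2.8%.

The forecast names dusk as leader, with 72% there, 27% at noon, 7% at dawn and 2.2% in winter, “about 75%, trimmed slightly for possible hot losses”.

The flasks give 57.8% at dusk, 27.8% at noon, 7.97% at dawn and 1.59% in winter, so dusk leads.

    starting material ⇌ intermediate (K = 0.304, k = 0.00904 s⁻¹, Ea = 71.0 kJ mol⁻¹, ΔH = 20.0 kJ mol⁻¹)
    second nucleophile + protic impurity → quenched reagent (k = 0.205 M⁻¹ s⁻¹, Ea = 45.0 kJ mol⁻¹)
    second nucleophile → decomposed reagent (k = 0.00211 s⁻¹, Ea = 83.0 kJ mol⁻¹)
    solid substrate ⇌ starting material, rate k4*(cs4 - [starting material]) while solid is left; crystals form when [starting material] > cs4 (solubility = 28.0 mM, k = 0.00956 s⁻¹)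
    second nucleophile + intermediate → other capture product (k = 3.49 M⁻¹ s⁻¹, Ea = 52.0 kJ mol⁻¹)
    first nucleophile + intermediate → target (k = 0.923 M⁻¹ s⁻¹, Ea = 41.0 kJ mol⁻¹)
    (constants at 5 °C)

Dusk's target stands 4.4 percentage points under the ceiling, with 28.7% of the solid still undissolved and 0% of the second nucleophile left at 2.00 min. The neighbour flask is dusk with 10 mM of solid. The same ceiling gives 26.1 mM in that time, more than this charge, so I expect its solid to be used up. That flask shows 0% of its solid left at 2.00 min, and its charge has split into 72.2% target and 27.7% other capture product.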